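(The runs are calculated on assumed constants, and the scatter is random.)

Without exchange, a racemate cannot put more left-handed material into left-handed substrate and left-handed product together than the half of the charge that began left-handed.

| flask | left-handed substrate | right-handed substrate | coupling partner | racemization catalyst | precatalyst | remark | time |
|---|---|---|---|---|---|---|---|
| west | 20 mM | 20 mM | 44 mM | 120 µM | 3 mM | run made earlier |  |
| flask | 20 mM | 20 mM | 44.0 mM | 58 µM | 3.0 mM |  | 10 d |

- west (time / h: left-handed product / %, right-handed product / %, left-handed substrate / %): 8.00: 12.3, 3.3, 42.9; 15.0: 21.0, 6.3, 36.9; 25.0: 29.1, 9.4, 30.7; 30.0: 31.7, 10.4, 28.8; 40.0: 36.5, 12.5, 26.0; 50.0: 40.7, 13.4, 24.0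

(scatter of a reading: 0.5 percentage points)

- left-handed product and right-handed product together, in percent of the left-handed substrate and right-handed substrate charged together, at 10 d
- excess of left-handed product over right-handed product in the product at 10 d
- whether the exchange between left-handed substrate and right-handed substrate keeps pace with the reaction: how far the product's excess at 10 d gets from its value without exchange to its value with instant exchange (above 80% keeps pace, below 20% hardly takes part, else lags behind)

- free catalyst is single-handed; left-handed substrate and right-handed substrate are mirror images of each other, charged as a racemate, each of them at the stated concentration
- an excess is below zero if the other one leads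
- no earlier run changes the charge of racemization catalyst; that part of a forecast is a guess

Does anything cross over? In the west run at 50.0 h, those two read 64.7% together, which is more than that half, so right-handed substrate has been turning into left-handed substrate.

What does this do to the product? Equal substrates are the zero of my scale: with the free catalyst single-handed, product formed from them can still carry an excess. The west reading at 50.0 h gives a left-to-right product ratio, the selectivity factor, of 3.04. I carry this reading as the equal-pool excess, the difference of the two products over their sum while the substrates stand equal: 50.5%.

Are they equal? By balance, right-handed substrate in the west run at 25.0 h stands at 30.8% against 30.7% left-handed, a gap of 0.1 percentage points with a scatter of 0.5 points per reading.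

Does this survive the new charge? The flask holds 58 µM of racemization catalyst against 120 µM, about half, and how exchange answers is a guess. If it follows that charge, the gap needed for the same traffic becomes twice as wide, which I expect to stay small beside the substrates. So I commit to 50.5% for the excess, with exchange keeping pace.

The forecast gives 87% of product (79% to 91%), an excess of 49.5% (43% to 54%), slightly below mine, and "keeps pace": “Halving the racemization catalyst, assuming linear dependence, still leaves exchange much faster than coupling”.

The flask gives 79.8% of product at 10 d, 7.2 points below the forecast, with an excess of 50.7%; exchange keeps pace, at 99.0% of the way.

coupling partner + free catalyst + left-handed substrate → free catalyst + left-handed product (k = 20000 /M²/h); coupling partner + free catalyst + right-handed substrate → free catalyst + right-handed product (k = 6500 /M²/h); left-handed substrate + racemization catalyst ⇌ right-handed substrate + racemization catalyst, rate k3*[racemization catalyst]*[left-handed substrate] forward; the back reaction follows from the equilibrium constant (k = 17000 /M/h); 2 free catalyst → spent catalyst (k = 4800 /M/h); coupling partner + precatalyst → free catalyst + spent reagent (k = 0.200 /M/h) By then 56.0% of the catalyst charged stands as spent catalyst. The equal-pool excess splits that product into 60.0% left-handed, and the flask holds 60.1%. With 11 mM of coupling partner and the other charges unchanged, the neighbouring flask makes 21.4% of product, which the same excess splits to 5.30% right-handed, and it holds 5.25%.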